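**Plan**
1. Retrosynthesis: the four phenolic O–H bonds become O–Si bonds, and each 3,4-dihydroxyphenyl ring (C1′ on the tetrahydrofuran, C3′/C4′ oxygenated) is cut at C1′–C2′ and C5′–C6′. C2′–C3′–C4′–C5′, the two oxygenated carbons with their CH neighbours, then form a symmetric 2,3-bis(silyloxy)buta-1,3-diene, and C1′/C6′ form an ethynyl group on C2 or C5 of the tetrahydrofuran.
2. The cis-2,5-diethynyl tetrahydrofuran is traced through the 2,5-dialdehyde to the C=C bond of the exo furan–maleic anhydride adduct.
3. Forward: the oxanorbornene forms first and its oxygen bridge becomes the tetrahydrofuran. The carbocyclic bridge is opened by ozonolysis and both formyl groups are homologated to alkynes. The two six-membered rings are then closed in one cobalt-catalysed [4+2] operation and dehydrogenated to the catechol rings.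
4. Stereochemistry: all four stereocentres (2,5-cis, 3,4-cis, 2,3-trans, 4,5-trans) come from the exo Diels–Alder adduct; no bond is made at C2 or C5 afterwards.

Key step: step 9

Remark: the target drawn, (2R,3S,4R,5S), is a meso compound, so only relative configuration has to be controlled. In each twofold transformation both equivalent sites react in one operation, and half-converted species are not counted as separate compounds.
Remark: the diene carries tert-butyldimethylsilyl enol ethers, which should tolerate the zinc salts of the catalyst and the quinone oxidant better than smaller silyl groups and should allow the cycloadduct and the arene to be purified.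

**Step 1**
Reactants: 1 furan; 2 maleic anhydride
Product: 3 exo-7-oxabicyclo[2.2.1]hept-5-ene-2,3-dicarboxylic anhydride (meso)
Conditions: toluene, rt, 24–48 h; crystalline adduct filtered off
Reagents that add atoms: none
Why: Diels–Alder reaction that is reversible at room temperature, so the thermodynamically preferred exo adduct should crystallise; it places the two carbonyl-bearing carbons cis to each other and anti to the C=C bridge, which sets the relative configuration of all four stereocentres of the target.

**Step 2**
Reactants: 3 exo anhydride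
Product: 4 exo,exo-7-oxabicyclo[2.2.1]hept-5-ene-2,3-diyldimethanol (meso)
Conditions: LiAlH4, THF, 0 °C → rt; H2O, aq. NaOH work-up
Reagents that add atoms: none
Why: Hydride reduction of a cyclic anhydride to the 1,4-diol, run at or below room temperature so that retro-Diels–Alder cleavage of the oxanorbornene does not intervene; no stereocentre is touched.

**Step 3**
Reactants: 4 exo,exo-diol
Product: 5 exo,exo-2,3-bis(tert-butyldimethylsilyloxymethyl)-7-oxabicyclo[2.2.1]hept-5-ene (meso)
Conditions: TBSCl, imidazole, DMF, rt
Reagents that add atoms: tert-butyldimethylsilyl chloride, CC(C)(C)[Si](C)(C)Cl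
Why: Standard imidazole-promoted silylation of primary alcohols; the silyl ethers are inert to ozone and to carbonate in methanol, which acetates would not be.

**Step 4**
Reactants: 5 bis(silyl ether)
Product: 7 meso-3,4-bis(tert-butyldimethylsilyloxymethyl)tetrahydrofuran-2,5-dicarbaldehyde (2,5-cis/3,4-cis/2,3-trans), via secondary ozonide 6 (not isolated)
Conditions: O3, CH2Cl2, −78 °C; then PPh3, −78 °C → rt; crude dialdehyde used at once
Reagents that add atoms: ozone, [O-][O+]=O
Why: Ozonolysis by the Criegee mechanism with phosphine reduction of the ozonide; the two alkene carbons become formyl groups that stay cis to each other and trans to the neighbouring arms because no ring stereocentre takes part.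

**Step 5**
Reactants: 7 dialdehyde; 8 dimethyl (1-diazo-2-oxopropyl)phosphonate
Product: 9 meso-2,5-diethynyl-3,4-bis(tert-butyldimethylsilyloxymethyl)tetrahydrofuran (2,5-cis/3,4-cis/2,3-trans)
Conditions: K2CO3, MeOH, 0 °C → rt
Reagents that add atoms: none
Why: Ohira–Bestmann variant of the Seyferth–Gilbert homologation (methanolysis to the diazomethylphosphonate, Horner–Wadsworth–Emmons-type olefination, loss of N2 and 1,2-hydride shift), mild enough that the α-alkoxy centres, already in their more stable 2,3-trans arrangement, should keep their configuration.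

**Step 6**
Reactants: 9 diyne bis(silyl ether)
Product: 10 meso-(2,5-diethynyltetrahydrofuran-3,4-diyl)dimethanol
Conditions: CSA (cat.), MeOH, rt
Reagents that add atoms: none
Why: Acid-catalysed methanolysis of primary silyl ethers, which leaves terminal alkynes and the ring ether alone and gives only a volatile methoxysilane beside the polar diol.

**Step 7**
Reactants: 10 diyne diol
Product: 11 meso-(2,5-diethynyltetrahydrofuran-3,4-diyl)bis(methylene) diacetate (ethynyl groups cis to each other and trans to the acetoxymethyl arms)
Conditions: Ac2O, pyridine, DMAP (cat.), CH2Cl2, 0 °C → rt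
Reagents that add atoms: acetic anhydride, CC(=O)OC(C)=O
Why: DMAP-catalysed acylation of primary alcohols; both acetates of the target are installed before any phenol exists, so no later esterification beside free catechols is needed.

**Step 8**
Reactants: 12 butane-2,3-dione
Product: 13 2,3-bis(tert-butyldimethylsilyloxy)buta-1,3-diene
Conditions: TBSOTf, Et3N, CH2Cl2, 0 °C → rt
Reagents that add atoms: tert-butyldimethylsilyl trifluoromethanesulfonate, CC(C)(C)[Si](C)(C)OS(=O)(=O)C(F)(F)F
Why: Soft enolisation and O-silylation of both carbonyl groups of a 1,2-diketone (silyl enol ether formation), which gives the symmetric electron-rich diene directly.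

**Step 9**
Reactants: 11 diyne diacetate; 13 bis(silyloxy)diene
Product: 14 meso-{2,5-bis[4,5-bis(tert-butyldimethylsilyloxy)cyclohexa-1,4-dien-1-yl]tetrahydrofuran-3,4-diyl}bis(methylene) diacetate
Conditions: 13 (3 equiv), CoBr2(dppe) (10 mol %; dppe = Ph2PCH2CH2PPh2), Zn dust (20 mol %), ZnI2 (20 mol %), CH2Cl2, rt, argon
Reagents that add atoms: none
Why: Zinc reduces the divalent cobalt bromide complex and ZnI2 removes halide, so a cationic monovalent cobalt–dppe centre binds the s-cis diene and one alkyne, couples them oxidatively to a trivalent cobaltacycle and closes the ring by reductive elimination. The closest known reaction type is the cobalt-catalysed neutral Diels–Alder reaction of terminal alkynes with 2,3-dialkyl- and 2-silyloxybuta-1,3-dienes, which delivers 1,4-cyclohexadienes. Each of the two six-membered carbocycles closes by an intermolecular [4+2] annulation in which the internal alkyne carbon bonds to one diene terminus and the terminal alkyne carbon to the other, four C–C bonds in all. No stereocentre is created, and the four ring stereocentres of 11 are spectators because the neutral aprotic medium cannot epimerise the propargylic C2–H and C5–H. The selectivity needed is chemoselectivity for diene–alkyne coupling over alkyne cyclotrimerisation and over Lewis-acid cleavage of the enol ethers; excess diene, the non-coordinating solvent and the robust tert-butyldimethylsilyl groups should secure it, while the twofold symmetry of the diene removes any regiochemical question.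

**Step 10**
Reactants: 14 bis(cyclohexadiene)
Product: 15 meso-{2,5-bis[3,4-bis(tert-butyldimethylsilyloxy)phenyl]tetrahydrofuran-3,4-diyl}bis(methylene) diacetate
Conditions: DDQ (2.1 equiv), benzene, rt
Reagents that add atoms: none
Why: DDQ dehydrogenation, in which hydride abstraction from a doubly allylic CH2 gives a silyloxy-stabilised cyclohexadienyl cation that loses a proton to the arene; this should be much faster than attack on the ether-flanked C–H bonds, so two equivalents in dry benzene should stop at the silylated catechols.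

**Step 11**
Reactants: 15 tetrakis(silyl) ether
Product: 16 [(2R,3S,4R,5S)-2,5-bis(3,4-dihydroxyphenyl)tetrahydrofuran-3,4-diyl]bis(methylene) diacetate (meso; the target)
Conditions: KHF2, MeOH, rt
Reagents that add atoms: none
Why: Bifluoride-mediated cleavage of aryl silyl ethers (fluoride attack at silicon with a phenoxide leaving group) under mildly acidic conditions in which primary acetates should neither migrate nor methanolyse, releasing the four phenols.

**Compound list**
1 | furan | c1ccoc1 | starting material
2 | maleic anhydride | O=C1C=CC(=O)O1 | starting material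
3 | exo-7-oxabicyclo[2.2.1]hept-5-ene-2,3-dicarboxylic anhydride (meso; anhydride ring on the side of the oxygen bridge) | O=C1OC(=O)[C@H]2[C@@H]1[C@@H]3C=C[C@H]2O3 | intermediate
4 | exo,exo-7-oxabicyclo[2.2.1]hept-5-ene-2,3-diyldimethanol (meso) | OC[C@@H]1[C@H](CO)[C@H]2C=C[C@@H]1O2 | intermediate
5 | exo,exo-2,3-bis(tert-butyldimethylsilyloxymethyl)-7-oxabicyclo[2.2.1]hept-5-ene (meso) | CC(C)(C)[Si](C)(C)OC[C@@H]1[C@H](CO[Si](C)(C)C(C)(C)C)[C@H]2C=C[C@@H]1O2 | intermediate
6 | secondary ozonide (bridging 1,2,4-trioxolane) of 5; the two trioxolane carbons are necessarily cis-bridged, and which of the two bridged epimers forms is left open because both give 7 | CC(C)(C)[Si](C)(C)OC[C@@H]1[C@H](CO[Si](C)(C)C(C)(C)C)[C@H]2C3OOC(O3)[C@@H]1O2 | intermediate (not isolated)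
7 | meso-3,4-bis(tert-butyldimethylsilyloxymethyl)tetrahydrofuran-2,5-dicarbaldehyde (formyl groups cis to each other, arms cis to each other, formyl trans to the adjacent arm) | CC(C)(C)[Si](C)(C)OC[C@@H]1[C@H](CO[Si](C)(C)C(C)(C)C)[C@@H](C=O)O[C@H]1C=O | intermediate
8 | dimethyl (1-diazo-2-oxopropyl)phosphonate | CC(=O)C(=[N+]=[N-])P(=O)(OC)OC | starting material
9 | meso-2,5-diethynyl-3,4-bis(tert-butyldimethylsilyloxymethyl)tetrahydrofuran (2,5-cis, 3,4-cis, 2,3-trans) | CC(C)(C)[Si](C)(C)OC[C@@H]1[C@H](CO[Si](C)(C)C(C)(C)C)[C@@H](C#C)O[C@H]1C#C | intermediate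
10 | meso-(2,5-diethynyltetrahydrofuran-3,4-diyl)dimethanol (same relative configuration) | OC[C@@H]1[C@H](CO)[C@@H](C#C)O[C@H]1C#C | intermediate
11 | meso-(2,5-diethynyltetrahydrofuran-3,4-diyl)bis(methylene) diacetate (ethynyl groups cis, trans to the arms) | CC(=O)OC[C@@H]1[C@H](COC(C)=O)[C@@H](C#C)O[C@H]1C#C | intermediate
12 | butane-2,3-dione | CC(=O)C(C)=O | starting material
13 | 2,3-bis(tert-butyldimethylsilyloxy)buta-1,3-diene | C=C(O[Si](C)(C)C(C)(C)C)C(=C)O[Si](C)(C)C(C)(C)C | intermediate
14 | meso-{2,5-bis[4,5-bis(tert-butyldimethylsilyloxy)cyclohexa-1,4-dien-1-yl]tetrahydrofuran-3,4-diyl}bis(methylene) diacetate (2,5-cis, 3,4-cis, 2,3-trans) | CC(=O)OC[C@@H]1[C@H](COC(C)=O)[C@@H](C2=CCC(O[Si](C)(C)C(C)(C)C)=C(O[Si](C)(C)C(C)(C)C)C2)O[C@H]1C1=CCC(O[Si](C)(C)C(C)(C)C)=C(O[Si](C)(C)C(C)(C)C)C1 | intermediate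
15 | meso-{2,5-bis[3,4-bis(tert-butyldimethylsilyloxy)phenyl]tetrahydrofuran-3,4-diyl}bis(methylene) diacetate (same relative configuration) | CC(=O)OC[C@@H]1[C@H](COC(C)=O)[C@@H](c2ccc(O[Si](C)(C)C(C)(C)C)c(O[Si](C)(C)C(C)(C)C)c2)O[C@H]1c1ccc(O[Si](C)(C)C(C)(C)C)c(O[Si](C)(C)C(C)(C)C)c1 | intermediate
16 | [(2R,3S,4R,5S)-2,5-bis(3,4-dihydroxyphenyl)tetrahydrofuran-3,4-diyl]bis(methylene) diacetate (meso) | CC(=O)OC[C@@H]1[C@H](COC(C)=O)[C@@H](c2ccc(O)c(O)c2)O[C@H]1c1ccc(O)c(O)c1 | target

**Step count**
Total: 11 steps. Longest linear sequence: 10 steps (steps 1–7 and 9–11); step 8 is a one-step side branch.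

**Steps most likely to fail**

Step 9. The crowded, electron-rich diene may enter the cobalt coordination sphere slowly. Alkyne cyclotrimerisation, coupling of the two cis-disposed ethynyl groups at one metal centre, zinc-induced loss of silyl groups, or arrest after the first ring closure could then overtake the twofold [4+2]. The fallback leaves at 7 and returns at 15, attaching ready-made aryl rings instead of building them:
- Pinnick oxidation of 7 (NaClO2, NaH2PO4, 2-methyl-2-butene, t-BuOH/H2O) should give meso-3,4-bis(tert-butyldimethylsilyloxymethyl)tetrahydrofuran-2,5-dicarboxylic acid F1.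
- N-Hydroxyphthalimide and N,N′-diisopropylcarbodiimide would convert it into the bis(1,3-dioxoisoindolin-2-yl) diester F2.
- In parallel, 4-bromocatechol would be silylated (TBSCl, imidazole) to 4-bromo-1,2-bis(tert-butyldimethylsilyloxy)benzene F3, and n-BuLi followed by ZnCl2 would turn this into [3,4-bis(tert-butyldimethylsilyloxy)phenyl]zinc chloride F4.
- Nickel-catalysed decarboxylative Negishi arylation of F2 with F4 (NiCl2(dme), 4,4′-di-tert-butyl-2,2′-bipyridine, THF/DMF, rt; dme = 1,2-dimethoxyethane) should give meso-2,5-bis[3,4-bis(tert-butyldimethylsilyloxy)phenyl]-3,4-bis(tert-butyldimethylsilyloxymethyl)tetrahydrofuran F5. Each C2/C5 radical should be captured anti to the adjacent silyloxymethyl arm.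
- CSA in MeOH at 0 °C should free only the two primary alcohols, aryl silyl ethers being acid-stable, to give meso-{2,5-bis[3,4-bis(tert-butyldimethylsilyloxy)phenyl]tetrahydrofuran-3,4-diyl}dimethanol F6.
- Acetylation (Ac2O, pyridine) rejoins the route at 15.

Step 10. Once the electron-rich arenes exist, over-oxidation may compete: hydride abstraction from the ether-flanked C2–H and C5–H, or oxidative loss of silyl groups towards o-quinones, especially if dehydrogenation of the second ring lags. The fallback leaves at 14 and returns at 16, oxidising at the oxygen-bearing carbons instead of the ring CH2 groups. Br2 (one equivalent per ring, CH2Cl2, −78 °C, then aq. NaHCO3) applies the known conversion of 1,2-bis(silyloxy)alkenes into 1,2-diketones. This should give meso-[2,5-bis(4,5-dioxocyclohex-1-en-1-yl)tetrahydrofuran-3,4-diyl]bis(methylene) diacetate F7, whose enolisation towards the activated CH2 groups gives the catechol rings. The target 16 would be reached directly, without steps 10 and 11.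

Step 5. Enolisation of the α-alkoxy aldehydes in carbonate/methanol may cause epimerisation at C2/C5, hemiacetal formation or aldol-type oligomerisation before both formyl groups are homologated. The fallback leaves at 7 and returns at 9 by a Corey–Fuchs sequence. CBr4 and PPh3 (CH2Cl2, 0 °C) should give meso-2,5-bis(2,2-dibromovinyl)-3,4-bis(tert-butyldimethylsilyloxymethyl)tetrahydrofuran F8 without base. n-BuLi (THF, −78 °C) then effects bromine–lithium exchange and Fritsch–Buttenberg–Wiechell rearrangement, and protonation of the bis(acetylide) gives 9.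

**Further compounds**
F1 | step 9 | meso-3,4-bis(tert-butyldimethylsilyloxymethyl)tetrahydrofuran-2,5-dicarboxylic acid | CC(C)(C)[Si](C)(C)OC[C@@H]1[C@H](CO[Si](C)(C)C(C)(C)C)[C@@H](C(=O)O)O[C@H]1C(=O)O
F2 | step 9 | bis(1,3-dioxoisoindolin-2-yl) meso-3,4-bis(tert-butyldimethylsilyloxymethyl)tetrahydrofuran-2,5-dicarboxylate | CC(C)(C)[Si](C)(C)OC[C@@H]1[C@H](CO[Si](C)(C)C(C)(C)C)[C@@H](C(=O)ON2C(=O)c3ccccc3C2=O)O[C@H]1C(=O)ON1C(=O)c2ccccc2C1=O
F3 | step 9 | 4-bromo-1,2-bis(tert-butyldimethylsilyloxy)benzene | Brc1ccc(O[Si](C)(C)C(C)(C)C)c(O[Si](C)(C)C(C)(C)C)c1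
F4 | step 9 | [3,4-bis(tert-butyldimethylsilyloxy)phenyl]zinc chloride | Cl[Zn]c1ccc(O[Si](C)(C)C(C)(C)C)c(O[Si](C)(C)C(C)(C)C)c1
F5 | step 9 | meso-2,5-bis[3,4-bis(tert-butyldimethylsilyloxy)phenyl]-3,4-bis(tert-butyldimethylsilyloxymethyl)tetrahydrofuran | CC(C)(C)[Si](C)(C)OC[C@@H]1[C@H](CO[Si](C)(C)C(C)(C)C)[C@@H](c2ccc(O[Si](C)(C)C(C)(C)C)c(O[Si](C)(C)C(C)(C)C)c2)O[C@H]1c1ccc(O[Si](C)(C)C(C)(C)C)c(O[Si](C)(C)C(C)(C)C)c1
F6 | step 9 | meso-{2,5-bis[3,4-bis(tert-butyldimethylsilyloxy)phenyl]tetrahydrofuran-3,4-diyl}dimethanol | OC[C@@H]1[C@H](CO)[C@@H](c2ccc(O[Si](C)(C)C(C)(C)C)c(O[Si](C)(C)C(C)(C)C)c2)O[C@H]1c1ccc(O[Si](C)(C)C(C)(C)C)c(O[Si](C)(C)C(C)(C)C)c1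
F7 | step 10 | meso-[2,5-bis(4,5-dioxocyclohex-1-en-1-yl)tetrahydrofuran-3,4-diyl]bis(methylene) diacetate | CC(=O)OC[C@@H]1[C@H](COC(C)=O)[C@@H](C2=CCC(=O)C(=O)C2)O[C@H]1C1=CCC(=O)C(=O)C1
F8 | step 5 | meso-2,5-bis(2,2-dibromovinyl)-3,4-bis(tert-butyldimethylsilyloxymethyl)tetrahydrofuran | CC(C)(C)[Si](C)(C)OC[C@@H]1[C@H](CO[Si](C)(C)C(C)(C)C)[C@@H](C=C(Br)Br)O[C@H]1C=C(Br)Br
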